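Assumption: the target has no stereocentre and its C2–C1' axis rotates freely at room temperature, so it is one achiral compound and no stereochemistry has to be set. TMP = 2,2,6,6-tetramethylpiperidin-1-yl; SPhos = 2-dicyclohexylphosphino-2',6'-dimethoxybiphenyl.

**Retrosynthetic overview**
1. Last bond, C2–C1': the ring-A chromone acts as a nucleophile at C2, normally its Michael-acceptor carbon, as a C2–zinc species (an α-oxyvinyl metal, i.e. a masked acyl anion and β-acylvinyl anion). The partner is the electrophilic C–Br carbon of 2-bromo-3-methoxyphenol; no protecting groups are used.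
2. Chromone ⇒ 2,5-dihydroxy-3,4,6-trimethoxyacetophenone plus one carbon from DMF-DMA; ring C is closed by the ortho OH.
3. Acetophenone ⇒ Elbs para-hydroxylation of 2-hydroxy-3,4,6-trimethoxyacetophenone ⇒ Friedel–Crafts acetylation with ortho-demethylation of 1,2,3,5-tetramethoxybenzene.
4. Ring order: ring A is bought and fully substituted first, ring C is closed onto it, ring B is attached intact in the last step.

**Route**

Step 1
Reactants: 1 1,2,3,5-tetramethoxybenzene
Product: 3 1-(2-hydroxy-3,4,6-trimethoxyphenyl)ethanone, via tetramethoxyacetophenone 2 (not isolated)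
Conditions: AcCl (1.2 equiv), AlCl3 (2.5 equiv), CH2Cl2, 0 °C → 25 °C, 12 h; ice/1 M HCl
Reagents that add atoms: acetyl chloride CC(=O)Cl
Why: Friedel–Crafts acylation takes one of the two equivalent free positions (each ortho to two OMe and para to one), and AlCl3 chelated to the new ketone then cleaves the ortho methyl ether that is buttressed by a neighbouring OMe (chelation-controlled ortho-demethylation), stopping at the hydrogen-bonded mono-phenol.

Step 2
Reactants: 3 1-(2-hydroxy-3,4,6-trimethoxyphenyl)ethanone
Product: 5 1-(2,5-dihydroxy-3,4,6-trimethoxyphenyl)ethanone, via aryl potassium sulfate 4 (not isolated)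
Conditions: K2S2O8 (1.1 equiv), 10% aq KOH, 0 → 20 °C, 24 h; acidify to pH 4, wash out unchanged 3 with Et2O; then aq HCl, 90 °C, 30 min, N2
Reagents that add atoms: potassium peroxodisulfate [K+].[K+].[O-]S(=O)(=O)OOS(=O)(=O)[O-]
Why: Elbs persulfate oxidation: the phenoxide attacks the peroxide O–O bond through its para carbon, the only free ring position, and acid hydrolysis of the resulting aryl sulfate frees the hydroquinone without touching the methyl ethers or the ketone.

Step 3
Reactants: 5 1-(2,5-dihydroxy-3,4,6-trimethoxyphenyl)ethanone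
Product: 7 6-hydroxy-5,7,8-trimethoxy-4H-chromen-4-one, via enaminone 6 (not isolated)
Conditions: DMF-DMA (1.5 equiv), toluene, 80 °C, N2, 3 h; evaporate; conc. HCl, CH2Cl2, 40 °C, 1 h
Reagents that add atoms: N,N-dimethylformamide dimethyl acetal COC(OC)N(C)C
Why: The methyl ketone condenses with DMF-DMA to the enaminone (limited reagent and temperature keep O-methylation of the free 5-OH down), and acid then drives 6-endo addition of the ortho OH with loss of dimethylamine (enaminone chromone synthesis).

Step 4
Reactants: 7 6-hydroxy-5,7,8-trimethoxy-4H-chromen-4-one; 8 2-bromo-3-methoxyphenol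
Product: 11 6,2'-dihydroxy-5,7,8,6'-tetramethoxyflavone, via C2-zincated chromone 9 (not isolated), via zinc aryloxide 10 (not isolated)
Conditions: 7, Zn(TMP)2·2MgCl2·2LiCl (1.6 equiv), THF, −30 °C, 1 h; add 8 (1.2 equiv), −30 → 0 °C; Pd(OAc)2 (5 mol %), SPhos (10 mol %), 55 °C, 12 h; aq NH4Cl, then 1 M HCl to pH 4
Reagents that add atoms: none
Why: Proposed new method: the amide base first takes the phenol proton, and MgCl2 bound to the C4 carbonyl acidifies the C2–H (α to the ring oxygen, β to C=O), so zincation occurs at C2 and not C3, turning this normally electrophilic carbon into an α-oxyvinyl zinc nucleophile (masked acyl anion); the C–Zn bond is too weakly basic to be quenched by zinc aryloxides and cannot ring-open, the remaining amide converts 8 into its zinc phenoxide, and zerovalent palladium with SPhos inserts into the hindered C–Br bond, after which transmetalation and reductive elimination form the C2–C1' bond (C–H zincation then Negishi cross-coupling); the closest known reactions are the C2 zincation/Negishi arylation of O-protected chromones with this base and Negishi couplings of aryl bromides that carry free OH groups.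

**Compound list**
1 | 1,2,3,5-tetramethoxybenzene | COc1cc(OC)c(OC)c(OC)c1 | starting material
2 | 1-(2,3,4,6-tetramethoxyphenyl)ethanone | CC(=O)c1c(OC)cc(OC)c(OC)c1OC | intermediate
3 | 1-(2-hydroxy-3,4,6-trimethoxyphenyl)ethanone | CC(=O)c1c(OC)cc(OC)c(OC)c1O | intermediate
4 | potassium 3-acetyl-4-hydroxy-2,5,6-trimethoxyphenyl sulfate | CC(=O)c1c(OC)c(OS(=O)(=O)[O-])c(OC)c(OC)c1O.[K+] | intermediate
5 | 1-(2,5-dihydroxy-3,4,6-trimethoxyphenyl)ethanone | CC(=O)c1c(OC)c(O)c(OC)c(OC)c1O | intermediate
6 | (E)-1-(2,5-dihydroxy-3,4,6-trimethoxyphenyl)-3-(dimethylamino)prop-2-en-1-one | CN(C)/C=C/C(=O)c1c(OC)c(O)c(OC)c(OC)c1O | intermediate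
7 | 6-hydroxy-5,7,8-trimethoxy-4H-chromen-4-one | COc1c(O)c(OC)c(OC)c2occc(=O)c12 | intermediate
8 | 2-bromo-3-methoxyphenol | COc1cccc(O)c1Br | starting material
9 | C2-zincated zinc aryloxide of 7, drawn as the monomeric form with one TMP–Zn on C2 and one on the 6-oxygen | COc1c(O[Zn]N2C(C)(C)CCCC2(C)C)c(OC)c(OC)c2oc([Zn]N3C(C)(C)CCCC3(C)C)cc(=O)c12 | intermediate
10 | (2-bromo-3-methoxyphenoxy)(2,2,6,6-tetramethylpiperidin-1-yl)zinc, drawn as the monomer | COc1cccc(O[Zn]N2C(C)(C)CCCC2(C)C)c1Br | intermediate
11 | 6-hydroxy-2-(2-hydroxy-6-methoxyphenyl)-5,7,8-trimethoxy-4H-chromen-4-one (6,2'-dihydroxy-5,7,8,6'-tetramethoxyflavone) | COc1cccc(O)c1-c1cc(=O)c2c(OC)c(O)c(OC)c(OC)c2o1 | target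

**Totals**
Total step count: 4. Longest linear sequence: 4 steps (1 → 3 → 5 → 7 → 11); 8 enters in the last step.

**Steps most likely to fail, with fallbacks**

Step 4 is the riskiest. Two unprotected phenols must be carried as zinc aryloxides, the zincation must go to C2 and not C3, and the aryl bromide is di-ortho-substituted and electron-rich. The fallback sets out from 7 and 8 and comes back at 11 with isolable, protected partners. Compound 7 is benzylated (BnBr, K2CO3, DMF, 25 °C) to 6-(benzyloxy)-5,7,8-trimethoxy-4H-chromen-4-one F1, and 8 is benzylated the same way to 1-(benzyloxy)-2-bromo-3-methoxybenzene F2. F1 is zincated with Zn(TMP)2·2MgCl2·2LiCl (0.6 equiv, THF, −30 °C) to bis[6-(benzyloxy)-5,7,8-trimethoxy-4-oxo-4H-chromen-2-yl]zinc F3. This is coupled with F2 (Pd(OAc)2, SPhos, 50 °C) to 6-(benzyloxy)-2-[2-(benzyloxy)-6-methoxyphenyl]-5,7,8-trimethoxy-4H-chromen-4-one F4. Hydrogenolysis of both benzyl ethers (H2, Pd/C, EtOAc, 25 °C) then gives 11.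

Step 2 is next. Elbs oxidations usually stop at modest conversion, and the electron-rich hydroquinone 5 is air-sensitive in base. The fallback sets out from 3 and comes back at 5 by way of the quinone oxidation level. Compound 3 is oxidised at its free para position with K2[ON(SO3)2] (aq KH2PO4/acetone, 0–20 °C, Teuber oxidation) to 2-acetyl-3,5,6-trimethoxy-1,4-benzoquinone F5. The quinone is reduced with Na2S2O4 (EtOAc/water, 25 °C) to 5.

Step 3 is third. DMF-DMA can methylate the free 5-OH, and the acetyl group is flanked by two ortho substituents. The fallback sets out from 5 and comes back at 7 without any alkylating reagent. Claisen formylation of 5 with ethyl formate and NaH (4 equiv, THF, 0 → 40 °C, N2) gives, after acidification, 3-(2,5-dihydroxy-3,4,6-trimethoxyphenyl)-3-oxopropanal F6 (present largely as its cyclic hemiacetal). Warming in AcOH with a trace of H2SO4 (60 °C) closes and dehydrates it to 7.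

**Further compounds**
F1 | step 4 | 6-(benzyloxy)-5,7,8-trimethoxy-4H-chromen-4-one | COc1c(OCc2ccccc2)c(OC)c(OC)c2occc(=O)c12
F2 | step 4 | 1-(benzyloxy)-2-bromo-3-methoxybenzene | COc1cccc(OCc2ccccc2)c1Br
F3 | step 4 | bis[6-(benzyloxy)-5,7,8-trimethoxy-4-oxo-4H-chromen-2-yl]zinc | COc1c(OCc2ccccc2)c(OC)c(OC)c2oc([Zn]c3cc(=O)c4c(OC)c(OCc5ccccc5)c(OC)c(OC)c4o3)cc(=O)c12
F4 | step 4 | 6-(benzyloxy)-2-[2-(benzyloxy)-6-methoxyphenyl]-5,7,8-trimethoxy-4H-chromen-4-one | COc1cccc(OCc2ccccc2)c1-c1cc(=O)c2c(OC)c(OCc3ccccc3)c(OC)c(OC)c2o1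
F5 | step 2 | 2-acetyl-3,5,6-trimethoxy-1,4-benzoquinone | CC(=O)C1=C(OC)C(=O)C(OC)=C(OC)C1=O
F6 | step 3 | 3-(2,5-dihydroxy-3,4,6-trimethoxyphenyl)-3-oxopropanal | O=CCC(=O)c1c(OC)c(O)c(OC)c(OC)c1O
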